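## Retrosynthetic overview

- **Feature:** in ring A the three oxygen-bearing carbons C8a, C5 and C7 lie ortho, ortho and para to the C4 carbonyl. Each aryl–oxygen bond of ring A (O1–C8a, C5–O, C7–O) can therefore be made by fluoride displacement on a 2,4,6-trifluorobenzoyl ring.
- **Last disconnections:** the three O-benzyl groups (hydrogenolysis), then C5–O and C7–O (benzyloxide SNAr on a 5,7-difluoroisoflavone).
- **Key disconnection:** O1–C8a of ring C, leading back to an α-hydroxymethylene deoxybenzoin whose enolate oxygen attacks an ortho C–F carbon.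
- **Fragments:** C2 comes from ethyl formate. C4–C4a comes from 2,4,6-trifluorophenyllithium and a ring B arylacetaldehyde. Ring B comes from 2,4,6-trimethoxybenzaldehyde by CHO-to-OH exchange, benzylation, re-formylation and one-carbon homologation.
- **Ring order:** rings A and B are bought as benzene rings, and ring C is the only ring formed.

Key step: step 9

Assumption: in step 10 the C7 fluoride (para to C4=O) is taken to leave first in DMF; the order is of no consequence because both fluorides are exchanged.

## Route

Step 1
Reactants: 1 2,4,6-trimethoxybenzaldehyde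
Product: 3 2,4,6-trimethoxyphenol, via 2,4,6-trimethoxyphenyl formate 2 (not isolated)
Conditions: mCPBA (1.1 equiv), CH2Cl2, 0 °C to rt; NaHCO3 aq wash, solvent exchange; then K2CO3 (cat.), MeOH, rt, N2
Reagents that add atoms: mCPBA, O=C(OO)c1cccc(Cl)c1
Why: Baeyer–Villiger (Dakin-type) oxidation, in which the very electron-rich aryl group migrates in preference to hydride and the aryl formate is then cleaved by base-catalysed transesterification with methanol, the methyl ethers being untouched.

Step 2
Reactants: 3 2,4,6-trimethoxyphenol; 4 benzyl bromide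
Product: 5 2-(benzyloxy)-1,3,5-trimethoxybenzene
Conditions: BnBr, K2CO3, DMF, rt to 50 °C, N2
Reagents that add atoms: benzyl bromide (4), BrCc1ccccc1
Why: Williamson ether synthesis by SN2 attack of the phenoxide on the benzylic bromide, benzyl being chosen so that it leaves in the final hydrogenolysis together with the ring A benzyl groups.

Step 3
Reactants: 5 2-(benzyloxy)-1,3,5-trimethoxybenzene
Product: 7 3-(benzyloxy)-2,4,6-trimethoxybenzaldehyde, via aryl iminium chloride 6 (not isolated)
Conditions: POCl3, DMF, 0 °C to rt; then H2O (ice)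
Reagents that add atoms: DMF, CN(C)C=O (formyl carbon); water, O (carbonyl oxygen)
Why: Vilsmeier–Haack formylation, in which the two free ring positions of 5 are equivalent by symmetry and each is ortho, ortho and para to the three methoxy groups, so that one aldehyde should result after hydrolysis of the iminium salt.

Step 4
Reactants: 7 3-(benzyloxy)-2,4,6-trimethoxybenzaldehyde
Product: 8 2-(benzyloxy)-1,3,5-trimethoxy-4-(2-methoxyethenyl)benzene (E/Z mixture)
Conditions: Ph3P(CH2OMe)Cl, KOt-Bu, THF, 0 °C to rt
Reagents that add atoms: (methoxymethyl)triphenylphosphonium chloride, [Cl-].COC[P+](c1ccccc1)(c1ccccc1)c1ccccc1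
Why: Wittig reaction with the non-stabilised methoxymethylene ylide, which is reactive enough for the hindered, electron-rich and non-enolisable aldehyde, the E/Z mixture being irrelevant because both isomers hydrolyse to the same aldehyde.

Step 5
Reactants: 8 2-(benzyloxy)-1,3,5-trimethoxy-4-(2-methoxyethenyl)benzene (E/Z mixture)
Product: 9 2-[3-(benzyloxy)-2,4,6-trimethoxyphenyl]acetaldehyde
Conditions: HCl (aq, 1 M, cat.), THF, dilute, rt to 40 °C; used at once
Reagents that add atoms: water, O
Why: acid-catalysed enol ether hydrolysis, in which protonation at the benzylic carbon gives the oxocarbenium ion, water adds and methanol leaves, while mild acid and dilution keep the nucleophilic ring B from condensing with the new aldehyde.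

Step 6
Reactants: 9 2-[3-(benzyloxy)-2,4,6-trimethoxyphenyl]acetaldehyde; 10 1,3,5-trifluorobenzene
Product: 12 2-[3-(benzyloxy)-2,4,6-trimethoxyphenyl]-1-(2,4,6-trifluorophenyl)ethan-1-ol (racemic), via 2,4,6-trifluorophenyllithium 11 (not isolated)
Conditions: 10 (1.3 equiv), n-BuLi (1.25 equiv), THF, −78 °C; then 9, −78 °C; AcOH, −78 °C
Reagents that add atoms: none
Why: lithiation of 10 at a C–H flanked by two fluorines followed by 1,2-addition of the weakly basic aryllithium to the aldehyde at −78 °C, where loss of LiF to the aryne and enolisation of 9 should stay slow, the new carbinol centre being racemic and erased in step 7.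

Step 7
Reactants: 12 2-[3-(benzyloxy)-2,4,6-trimethoxyphenyl]-1-(2,4,6-trifluorophenyl)ethan-1-ol (racemic)
Product: 13 2-[3-(benzyloxy)-2,4,6-trimethoxyphenyl]-1-(2,4,6-trifluorophenyl)ethan-1-one
Conditions: Dess–Martin periodinane, CH2Cl2, 0 °C to rt
Reagents that add atoms: none
Why: Dess–Martin oxidation of a secondary benzylic alcohol under neutral, non-nucleophilic conditions that leave the aryl fluorides, the benzyl ether and the electron-rich ring B alone.

Step 8
Reactants: 13 2-[3-(benzyloxy)-2,4,6-trimethoxyphenyl]-1-(2,4,6-trifluorophenyl)ethan-1-one; 14 ethyl formate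
Product: 16 (Z)-2-[3-(benzyloxy)-2,4,6-trimethoxyphenyl]-3-hydroxy-1-(2,4,6-trifluorophenyl)prop-2-en-1-one, via sodium enolate 15 (not isolated)
Conditions: NaH (1.1 equiv), THF, 0 °C, Ar; then HCO2Et (5 equiv), 0 °C to rt; HCl (aq, 1 M), 0 °C
Reagents that add atoms: ethyl formate (14), CCOC=O
Why: crossed Claisen condensation (C-formylation), in which 13 is first turned fully into its enolate with only a slight excess of NaH, so that the ethoxide released is consumed at once in deprotonating the far more acidic product and stays as ethanol rather than as a nucleophile for the fluorinated ring, while the tight sodium chelate in THF holds the enolate oxygen away from the ortho fluorines until the acid quench.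

Step 9
Reactants: 16 (Z)-2-[3-(benzyloxy)-2,4,6-trimethoxyphenyl]-3-hydroxy-1-(2,4,6-trifluorophenyl)prop-2-en-1-one
Product: 18 3-[3-(benzyloxy)-2,4,6-trimethoxyphenyl]-5,7-difluoro-4H-chromen-4-one, via potassium enolate 17 (not isolated)
Conditions: K2CO3 (2 equiv), dry DMF (0.02 M), rt to 60 °C
Reagents that add atoms: none
Why: K2CO3 removes the acidic enol proton, and in DMF the loosely ion-paired enolate 17 can turn about the C3–C4 bond out of its chelated U shape, which places the formyl-derived oxygen over one of the ortho C–F carbons of the twisted aroyl ring. This oxygen adds to C8a to give a Meisenheimer anion whose charge runs through C4a into the C4 carbonyl and is helped inductively by the two fluorines meta to the point of attack; loss of fluoride then restores the arene and leaves the O1–C8a bond. The closest known reaction type is the intramolecular SNAr O-arylation of 2-fluorobenzoyl 1,3-dicarbonyl enolates to chromones, the oxygen counterpart of the base-induced ring closure of fluoroquinolone syntheses. Ring C closes as a six-membered ring by addition–elimination, formally 6-endo-trig on the C8a=C4a–C4=O vinylogous acyl fluoride, with the departing fluoride on a bond outside the new ring. No stereocentre is created, and the Z geometry needed for closure (O1 and C4 cis on C2=C3) is that of the enolate itself. The step needs oxygen rather than carbon attack, one ortho fluorine out of two and no attack at the para fluorine: attack by C3 or by the C4 oxygen would require a four-membered ring, the two ortho fluorines are interchanged by rotation about C4–C4a, and the para fluorine is out of intramolecular reach while high dilution holds back the intermolecular reaction.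

Step 10
Reactants: 18 3-[3-(benzyloxy)-2,4,6-trimethoxyphenyl]-5,7-difluoro-4H-chromen-4-one
Product: 20 5,7-bis(benzyloxy)-3-[3-(benzyloxy)-2,4,6-trimethoxyphenyl]-4H-chromen-4-one, via 7-benzyloxy-5-fluoro isoflavone 19 (not isolated)
Conditions: BnOH (3 equiv), NaH (2.6 equiv), THF, 0 °C; then 18, dry DMF, 0 to 50 °C; AcOH quench
Reagents that add atoms: benzyl alcohol, OCc1ccccc1
Why: twofold intermolecular SNAr, in which C7–F is para and C5–F ortho to the C4 carbonyl so that benzyloxide should replace both in turn, while addition of the alkoxide at C2 is reversible and does no lasting harm as long as water is excluded.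

Step 11
Reactants: 20 5,7-bis(benzyloxy)-3-[3-(benzyloxy)-2,4,6-trimethoxyphenyl]-4H-chromen-4-one
Product: 21 5,7-dihydroxy-3-(3-hydroxy-2,4,6-trimethoxyphenyl)-4H-chromen-4-one (target)
Conditions: H2 (1 atm), Pd/C (10 wt%), EtOAc–MeOH, rt, stopped after uptake of three equivalents
Reagents that add atoms: none
Why: catalytic hydrogenolysis of the three aryl benzyl ethers, which should be faster than reduction of the C2=C3 bond shielded by the di-ortho-substituted ring B, the methyl ethers being inert.

## Compound list

| No. | Name | SMILES | Role |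
|---|---|---|---|
| 1 | 2,4,6-trimethoxybenzaldehyde | COc1cc(OC)c(C=O)c(OC)c1 | starting material |
| 2 | 2,4,6-trimethoxyphenyl formate (not isolated) | COc1cc(OC)c(OC=O)c(OC)c1 | intermediate |
| 3 | 2,4,6-trimethoxyphenol | COc1cc(OC)c(O)c(OC)c1 | intermediate |
| 4 | benzyl bromide | BrCc1ccccc1 | starting material |
| 5 | 2-(benzyloxy)-1,3,5-trimethoxybenzene | COc1cc(OC)c(OCc2ccccc2)c(OC)c1 | intermediate |
| 6 | [3-(benzyloxy)-2,4,6-trimethoxybenzylidene]dimethylammonium chloride (not isolated) | COc1cc(OC)c(C=[N+](C)C)c(OC)c1OCc1ccccc1.[Cl-] | intermediate |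
| 7 | 3-(benzyloxy)-2,4,6-trimethoxybenzaldehyde | COc1cc(OC)c(C=O)c(OC)c1OCc1ccccc1 | intermediate |
| 8 | 2-(benzyloxy)-1,3,5-trimethoxy-4-(2-methoxyethenyl)benzene (E/Z mixture) | COC=Cc1c(OC)cc(OC)c(OCc2ccccc2)c1OC | intermediate |
| 9 | 2-[3-(benzyloxy)-2,4,6-trimethoxyphenyl]acetaldehyde | O=CCc1c(OC)cc(OC)c(OCc2ccccc2)c1OC | intermediate |
| 10 | 1,3,5-trifluorobenzene | Fc1cc(F)cc(F)c1 | starting material |
| 11 | 2,4,6-trifluorophenyllithium (not isolated) | [Li]c1c(F)cc(F)cc1F | intermediate |
| 12 | 2-[3-(benzyloxy)-2,4,6-trimethoxyphenyl]-1-(2,4,6-trifluorophenyl)ethan-1-ol (racemic) | OC(Cc1c(OC)cc(OC)c(OCc2ccccc2)c1OC)c1c(F)cc(F)cc1F | intermediate |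
| 13 | 2-[3-(benzyloxy)-2,4,6-trimethoxyphenyl]-1-(2,4,6-trifluorophenyl)ethan-1-one | O=C(Cc1c(OC)cc(OC)c(OCc2ccccc2)c1OC)c1c(F)cc(F)cc1F | intermediate |
| 14 | ethyl formate | CCOC=O | starting material |
| 15 | sodium enolate of 13 (not isolated; double-bond geometry of no consequence) | [Na+].[O-]C(=Cc1c(OC)cc(OC)c(OCc2ccccc2)c1OC)c1c(F)cc(F)cc1F | intermediate |
| 16 | (Z)-2-[3-(benzyloxy)-2,4,6-trimethoxyphenyl]-3-hydroxy-1-(2,4,6-trifluorophenyl)prop-2-en-1-one | O/C=C(\C(=O)c1c(F)cc(F)cc1F)c1c(OC)cc(OC)c(OCc2ccccc2)c1OC | intermediate |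
| 17 | potassium enolate of 16 (not isolated) | [K+].[O-]/C=C(\C(=O)c1c(F)cc(F)cc1F)c1c(OC)cc(OC)c(OCc2ccccc2)c1OC | intermediate |
| 18 | 3-[3-(benzyloxy)-2,4,6-trimethoxyphenyl]-5,7-difluoro-4H-chromen-4-one | COc1cc(OC)c(-c2coc3cc(F)cc(F)c3c2=O)c(OC)c1OCc1ccccc1 | intermediate |
| 19 | 7-(benzyloxy)-3-[3-(benzyloxy)-2,4,6-trimethoxyphenyl]-5-fluoro-4H-chromen-4-one (not isolated) | COc1cc(OC)c(-c2coc3cc(OCc4ccccc4)cc(F)c3c2=O)c(OC)c1OCc1ccccc1 | intermediate |
| 20 | 5,7-bis(benzyloxy)-3-[3-(benzyloxy)-2,4,6-trimethoxyphenyl]-4H-chromen-4-one | COc1cc(OC)c(-c2coc3cc(OCc4ccccc4)cc(OCc4ccccc4)c3c2=O)c(OC)c1OCc1ccccc1 | intermediate |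
| 21 | 5,7-dihydroxy-3-(3-hydroxy-2,4,6-trimethoxyphenyl)-4H-chromen-4-one | COc1cc(OC)c(-c2coc3cc(O)cc(O)c3c2=O)c(OC)c1O | target |

## Step count

- Total step count: 11.
- Longest linear sequence: 11 steps (1 to 21). The lithiation of 10 is part of step 6.

## Steps most likely to fail

**Step 9.**
- What may go wrong: the enolate may lose its formyl group by retro-Claisen cleavage (adventitious water, carbonate) faster than it closes. It may also attack the para C–F carbon of a second molecule and oligomerise.
- Fallback (sets out from 9, comes back at 21): ring A is taken with its oxygens already in place, and ring C is closed at O1–C2 instead.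
- Aldehyde 9 would be oxidised under Pinnick conditions (NaClO2, NaH2PO4, 2-methylbut-2-ene, t-BuOH–H2O) to 2-[3-(benzyloxy)-2,4,6-trimethoxyphenyl]acetic acid F1.
- Friedel–Crafts acylation of phloroglucinol with this acid in BF3·OEt2 (70 °C) should give 2-[3-(benzyloxy)-2,4,6-trimethoxyphenyl]-1-(2,4,6-trihydroxyphenyl)ethan-1-one F2.
- One-carbon insertion with DMF, BF3·OEt2 and MsCl (the classical deoxybenzoin closure) should give 3-[3-(benzyloxy)-2,4,6-trimethoxyphenyl]-5,7-dihydroxy-4H-chromen-4-one F3.
- Hydrogenolysis as in step 11 then leads to 21.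

**Step 10.**
- What may go wrong: benzyloxide may attack C2, opening ring C. With traces of water, C2 is then lost irreversibly as formate during or after the fluoride exchange.
- Fallback (sets out from 18, comes back at 20): the opening is accepted, and ring C is rebuilt by an O1–C2 closure.
- The exchange would be driven with a larger excess of NaOBn under strictly dry conditions, where the opening is reversible and the closed, activated form stays available.
- The crude mixture of closed and opened forms would then be treated on purpose with NaOH (aq)–EtOH. This should converge on 1-[2,4-bis(benzyloxy)-6-hydroxyphenyl]-2-[3-(benzyloxy)-2,4,6-trimethoxyphenyl]ethan-1-one F4.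
- Heating F4 with N,N-dimethylformamide dimethyl acetal in toluene should pass through 1-[2,4-bis(benzyloxy)-6-hydroxyphenyl]-2-[3-(benzyloxy)-2,4,6-trimethoxyphenyl]-3-(dimethylamino)prop-2-en-1-one F5. Its phenol adds to the enaminone and expels the amine to give 20.

**Step 8.**
- What may go wrong: ethoxide may displace ring fluorides if free alkoxide builds up. C-formylation may be sluggish or reversible at the carbon flanked by two di-ortho-substituted aryl groups.
- Fallback (sets out from 13, comes back at 16): aminomethylenation followed by hydrolysis replaces the Claisen condensation.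
- Ketone 13 would be heated with N,N-dimethylformamide dimethyl acetal in toluene (90 °C) to give 2-[3-(benzyloxy)-2,4,6-trimethoxyphenyl]-3-(dimethylamino)-1-(2,4,6-trifluorophenyl)prop-2-en-1-one F6.
- Hydrolysis with HCl (aq, 1 M)–THF at rt should give 16. The amine leaves as its non-nucleophilic salt.

## Further compounds

F1 | step 9 | 2-[3-(benzyloxy)-2,4,6-trimethoxyphenyl]acetic acid | OC(=O)Cc1c(OC)cc(OC)c(OCc2ccccc2)c1OC
F2 | step 9 | 2-[3-(benzyloxy)-2,4,6-trimethoxyphenyl]-1-(2,4,6-trihydroxyphenyl)ethan-1-one | O=C(Cc1c(OC)cc(OC)c(OCc2ccccc2)c1OC)c1c(O)cc(O)cc1O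
F3 | step 9 | 3-[3-(benzyloxy)-2,4,6-trimethoxyphenyl]-5,7-dihydroxy-4H-chromen-4-one | COc1cc(OC)c(-c2coc3cc(O)cc(O)c3c2=O)c(OC)c1OCc1ccccc1
F4 | step 10 | 1-[2,4-bis(benzyloxy)-6-hydroxyphenyl]-2-[3-(benzyloxy)-2,4,6-trimethoxyphenyl]ethan-1-one | O=C(Cc1c(OC)cc(OC)c(OCc2ccccc2)c1OC)c1c(O)cc(OCc2ccccc2)cc1OCc1ccccc1
F5 | step 10 | 1-[2,4-bis(benzyloxy)-6-hydroxyphenyl]-2-[3-(benzyloxy)-2,4,6-trimethoxyphenyl]-3-(dimethylamino)prop-2-en-1-one | CN(C)C=C(C(=O)c1c(O)cc(OCc2ccccc2)cc1OCc1ccccc1)c1c(OC)cc(OC)c(OCc2ccccc2)c1OC
F6 | step 8 | 2-[3-(benzyloxy)-2,4,6-trimethoxyphenyl]-3-(dimethylamino)-1-(2,4,6-trifluorophenyl)prop-2-en-1-one | CN(C)C=C(C(=O)c1c(F)cc(F)cc1F)c1c(OC)cc(OC)c(OCc2ccccc2)c1OC
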